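The numbers in the tables are calculated on assumed constants; scatter was added.

Time is the setting to count in. Saturday's and Friday's flasks each stand for 30 min, and the earlier runs were read up to 20.0 min, so the question is how many halvings fit into that time.

the same everywhere: substrate 1.5 M; free catalyst 16 mol%
- alder: reagent 0.77 equiv; run made earlier
- oak: reagent 1.2 equiv; run made earlier
- Saturday's: reagent 0.950 equiv; time 30 min
- Friday's: reagent 1.40 equiv; time 30 min

The flasks differ in reagent and in time. Alder's 0.77 equiv lies below one equivalent, so reagent is its limiting reagent and caps product at 77.0 % of the substrate. Oak's 1.2 equiv lies above one equivalent, so there substrate is the limiting charge.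

| run | time / min | substrate / % | catalyst intermediate B / % | product / % |
|---|---|---|---|---|
| alder | 1.50 | 98 | 0 | 6 |
| alder | 4.00 | 81 | 2 | 18 |
| alder | 10.0 | 62 | 2 | 38 |
| alder | 20.0 | 42 | 0 | 58 |
| oak | 1.50 | 92 | 0 | 6 |
| oak | 4.00 | 79 | 3 | 22 |
| oak | 10.0 | 47 | 0 | 48 |
| oak | 20.0 | 25 | 0 | 81 |

(readings scatter by 2 percentage points)

Catalyst intermediate B reads from 0 % to 3 %, close to the scatter of 2 percentage points, so it is a trace. What can be followed is the shortfall, the part of the limiting charge not yet turned into product, much as an engineer follows the error of a first-order lag.

In alder the shortfall falls to 19.0 % of the substrate by 20.0 min, which gives the limiting-charge half-life, the time in which the shortfall halves: 9.91 min. In oak, [substrate] reads 25 % at the same time, which gives 10.0 min, a separate reading of about the same size.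

1. which of these there is most of at the end, counted by the substrate in it, Saturday's (substrate / catalyst intermediate B / product)
2. which of these there is most of at the end, counted by the substrate in it, Friday's (substrate / catalyst intermediate B / product)
3. final amount of the leader among these, as a percentage of the substrate charged, in Saturday's
4. final amount of the leader among these, as a percentage of the substrate charged, in Friday's

Saturday's 0.950 equiv again leaves reagent limiting, so 3.03 half-lives leave 12.3 % of the shortfall and give product 83.4 %. Friday's substrate is limiting, and its reagent excess exceeds oak's, so product should reach about 87.7 % or a little more.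

The forecast, from a “simple second-order fit”, puts product in the lead with 75 % on Saturday's, lower than this reckoning, and 90 % on Friday's.

The simulation puts product in the lead, with 80.0 % in Saturday's flask and 92.6 % in Friday's.

    reagent + free catalyst → catalyst intermediate A (k = 0.0180 M⁻¹ s⁻¹)
    substrate + catalyst intermediate A ⇌ catalyst intermediate B (K = 1.80 M⁻¹, k = 0.0100 M⁻¹ s⁻¹)
    catalyst intermediate B → free catalyst + product (k = 0.250 s⁻¹)
    free catalyst ⇌ dormant form (K = 1.10, k = 0.0240 s⁻¹)

Saturday's shortfall stands at 15.8 % of the reagent charge at 30 min, more than the 12.3 % reckoned. Read at 50 min, the same flask is 5.05 half-lives on, so the carried half-life leaves 3.02 % of the shortfall and gives product 92.1 %. That flask reads 90.4 % product, a shortfall of 4.84 % of the reagent charge.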